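Friday's run stalled: its product crept from 5.9% at 6.00 h to 7.8% at 15.0 h, while Saturday's flask, with a higher loading, a warmer bath and the same impurity, went on to 79.6% at 144 h.

| setting | Saturday's | Friday's | flask |
|---|---|---|---|
| substrate | 0.040 M | 0.040 M | 0.040 M |
| free enzyme | 0.02 mol% | 0.013 mol% | 0.02 mol% |
| impurity | 6.1 µM | 6.1 µM | 6.1 µM |
| temperature | 20 °C | 15 °C | 20 °C |
| remark | the very flask that is asked about, followed so far | run made earlier |  |
| time |  |  | 8.0 d |

| run | time / h | product / % |
|---|---|---|
| Saturday's | 12.0 | 21.6 |
| Saturday's | 30.0 | 43.6 |
| Saturday's | 72.0 | 68.2 |
| Saturday's | 144 | 79.6 |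
| Friday's | 1.33 | 2.8 |
| Friday's | 3.00 | 4.7 |
| Friday's | 6.00 | 5.9 |
| Friday's | 15.0 | 7.8 |

(readings scatter by 0.5 percentage points)

- autumn: at 8.0 d raise the temperature by 20 K, then wait 15 d
- midnight: at 8.0 d add free enzyme, 100% of the amount charged, then wait 15 d
- dusk: at 8.0 d take out 90% of the product then present, then wait 15 d
- dawn: change nothing and wait 15 d more

- product taken out counts as made
- candidate steps: substrate + free enzyme -> product + free enzyme; free enzyme -> unfolded enzyme; free enzyme + impurity -> spent catalyst
- additions bring no volume worth counting

- product, in percent of the substrate first charged, at 8.0 d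
- the option that brings most further product ("none" if no option brings more than 2 percentage points) (autumn / midnight / dusk / dawn / none)
- product present, with what was taken out counted in, in percent of the substrate first charged, after autumn
- product present, with what was taken out counted in, in percent of the substrate first charged, after midnight

I distrusted curve shapes and counted instead, taking one impurity to remove one free enzyme. Friday's run charged less free enzyme, 5.20 µM, than impurity, 6.1 µM, so by that count capture could end with no free enzyme in Friday's run. Saturday's flask charged 8.00 µM. I called the free enzyme charged minus the impurity charged the margin, which for Saturday's flask is 1.90 µM, a quarter of the charge.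

The ladder then read as follows. The first rung I took to be capture: in Friday's run the pace per enzyme charged fell from 162 h⁻¹ in the opening interval to 16.2 h⁻¹ in the last, after 600 turnovers in total. On the next rung I took Saturday's survivors to do the work, at 257 h⁻¹ each, reckoned on the margin, between the first two readings. On the last rung, between Saturday's last two readings, that pace was 33.3 h⁻¹. The pace dropped by a factor of 7.72, which is more than the factor of 2.58 for the mean substrate left over the same intervals. The readings could not tell me whether survivors were dying or the step was steep in substrate.

Holding the last interval's pace to 8.0 d gave me a high estimate of 87.2%, since that pace had been dropping. Adding the charge again should raise the margin to 9.90 µM, 5.21 times the old one, so I expected midnight to win. The forecast said 82%, midnight, 83.5% after autumn and 99.9% after midnight, on the ground “Fresh enzyme meets no impurity”.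

The flask gave 83.1% at 8.0 d, and midnight brought 12 percentage points further, to 95.2%, against 7.2 points for dawn, while autumn ended at 84.4%. The steps were these:

    substrate + free enzyme → product + free enzyme, rate k1*[substrate]^3*[free enzyme]/(1 + ([substrate]/Kh1)^3) (21.5 mM, k = 10900 M⁻³ s⁻¹, Ea = 23.0 kJ mol⁻¹)
    free enzyme → unfolded enzyme (k = 1.28 × 10⁻⁷ s⁻¹, Ea = 186 kJ mol⁻¹)
    free enzyme + impurity → spent catalyst (k = 66.4 M⁻¹ s⁻¹, Ea = 40.0 kJ mol⁻¹)
    (constants at 20 °C)

In this flask free enzyme stood at 23.5% of its charge at 19.2 h and 21.7% at 192 h, against the margin's 23.8%. In the neighbour with 1.5 × 10⁻⁵ M of impurity the margin is −7.00 µM, which leaves 46.7% of its impurity unspent by the count, and that flask held 46.7% at 192 h, with product at 2.67%.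

All runs come from a simulation for substances that don't exist.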